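The left-handed product of the red run could not have come from the left-handed substrate as charged: it reached 74.9% of the two substrates together, and that substrate was half of the charge. So right-handed substrate had to be turning into left-handed while the catalyst worked.

common to all: left-handed substrate 0.40 M; right-handed substrate 0.40 M

|  | reagent | free catalyst | added ligand | remark | time |
|---|---|---|---|---|---|
| green | 2 equiv | 0.28 mol% | 3 mM | run made earlier |  |
| red | 2 equiv | 0.63 mol% | 3 mM | run made earlier |  |
| east | 2.00 equiv | 0.42 mol% | 3.0 mM |  | 2.5 h |
| north | 2.00 equiv | 0.42 mol% | 3.0 mM |  | 1.5 h |

- green (time / min: right-handed substrate / %, left-handed substrate / %, left-handed product / %): 10.0: 45.2, 41.9, 12.8; 20.0: 40.8, 36.7, 20.1; 50.0: 31.0, 29.1, 38.0; 120: 18.7, 17.3, 59.3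
- red (time / min: right-handed substrate / %, left-handed substrate / %, left-handed product / %): 30.0: 27.2, 24.1, 44.7; 60.0: 17.8, 16.2, 62.5; 90.0: 13.6, 13.3, 70.2; 120: 10.6, 10.1, 74.9

(each reading ± 0.5 percentage points)

- free catalyst is single-handed; left-handed substrate and right-handed substrate are mirror images of each other, charged as a racemate, each of them at the stated concentration
- what was read earlier has a scatter of 0.5 percentage points, one standard deviation
- an excess is the difference of the two amounts in percent of their sum
- an excess is below zero if the other one leads

- the flask that ends with the higher excess of right-handed substrate over left-handed substrate among what is left of the two, or "neither" when 2 percentage points or less lies between them (east / north / neither)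
- excess of right-handed substrate over left-handed substrate among what is left of the two at the end, east
- excess of right-handed substrate over left-handed substrate among what is left of the two at the end, north

I wrote the balance of the reagent first. Its charge equals the two substrates together, 0.800 M, so with one reagent per product, the substrates and the reagent are each the limiting reagent, and the fraction f of [reagent] left is also the fraction of substrates left. In both runs 1/f climbed about straight, with end slopes of 0.0148 /min in green and 0.0319 /min in red. Scaled by loading and averaged, these gave a drain constant of 0.0218 /min: the share of what is left lost per minute at full reagent. The drain is this constant times f, with f 33.8% for north and 23.5% for east.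

As a model I took the excess as a lag times the drain: the drain creates the excess, and the interconversion of the two substrates removes it. Single readings gave lags from 1.30 min (red at 90.0 min) to 7.29 min (green at 120 min), a spread of scattered readings and no bounds on a flask. So I averaged each run, which gave 4.60 min for green and 3.24 min for red, and I used these two means as a working bracket, an estimate and not a proof. It put north at 2.39% to 3.38% and east at 1.66% to 2.35%. Even the widest pair lay 1.7 percentage points apart, against a margin of 2 points, so I answered neither.

The forecast, at 2.8% for north and 1.9% for east, stood inside both brackets: “The gap is under 2 points, so neither.”

The flasks gave 2.84% for north and 2.02% for east: neither.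

    left-handed substrate ⇌ right-handed substrate (k = 0.130 /min)
    reagent + catalyst intermediate B → free catalyst + right-handed product (k = 11.0 /M/min)
    reagent + catalyst intermediate A → free catalyst + left-handed product (k = 26.0 /M/min)
    free catalyst + right-handed substrate ⇌ catalyst intermediate B (K = 0.770 /M, k = 740 /M/min)
    free catalyst + left-handed substrate ⇌ catalyst intermediate A (K = 5.30 /M, k = 1500 /M/min)
    2 free catalyst ⇌ resting dimer, settled at all times (K = 670 /M)
    free catalyst + added ligand ⇌ idle complex (K = 730 /M, k = 43.0 /M/min)

Divided by north's drain at the 34% of reagent left, the result gives a lag of 3.83 min, inside my working bracket. East's excess stands so low mainly because of the passing of left-handed substrate into right-handed substrate, both ways: with that step taken away, east ended at 94.4%, not 2.02%.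

(The runs were generated by integration from invented constants; noise was put on by code.)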